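**Plan**
1. Retrosynthetic cuts: (a) O1–C2 and C2–C3 of the 2,2-dimethyl-2H-pyran ring, i.e. excision of the CMe2 carbon to leave a benzofuran; (b) the aryl–CH2 bond between the resorcinol ring and the propane chain; (c) the aryl–prenyl bond at C5; (d) the aryl–CMe2 bond of the 1,1-dimethylallyl group, back to an O-prenyl ether.
2. Enabling feature: O1–C8a–C4a–C4=C3 of the pyran is the O1–C7a–C3a–C3=C2 array of a 7-oxygenated benzofuran. Its O–C2 (vinyl) bond is the one bond that accepts two electrons, and the missing ring atom (C2 with both methyl groups) is the carbonyl carbon of acetone.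
3. Ring B, forward: eugenyl acetate is brominated para to OMe, iodinated ortho to OH, closed to the benzofuran by Sonogashira coupling/cyclisation, switched from Me to MOM and prenylated by Stille coupling. The aromatic furan rides through the BBr3, Pd and borane steps as a robust stand-in for the chromene.
4. Ring A, forward: 4-bromoresorcinol is O-prenylated, rearranged (Claisen) to the 1,1-dimethylallyl phenol and bis-MOM protected. The halves are joined by 9-BBN hydroboration of the allyl group and B-alkyl Suzuki coupling.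
5. Late one-carbon ring expansion of the furan (five-membered) to the pyran (six-membered) by reductive O–C2 scission, acetone capture and acid closure, then global MOM removal.
6. Stereochemistry: the target is achiral; its only geometric element, the cis C3=C4 bond, is inherited from the ring-locked C2=C3 of the benzofuran.

Key step: step 12

Remark: the target SMILES has no stereocentre, so "single enantiomer" is taken to mean the constitution as drawn; no enantiocontrol is needed.

**Route**

Step 1
Reactants: 1 2-methoxy-4-(prop-2-en-1-yl)phenyl acetate (eugenyl acetate); 2 N-bromosuccinimide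
Product: 3 5-bromo-2-methoxy-4-(prop-2-en-1-yl)phenyl acetate
Conditions: NBS (1.05 equiv), MeCN, 0 → 25 °C, dark
Reagents that add atoms: N-bromosuccinimide (2), O=C1CCC(=O)N1Br
Why: Electrophilic aromatic bromination; with the phenol oxygen damped as its acetate the methoxy group directs para, to the position ortho to the allyl group, and NBS in MeCN should brominate the activated arene faster than the isolated terminal alkene.

Step 2
Reactants: 3 5-bromo-2-methoxy-4-(prop-2-en-1-yl)phenyl acetate
Product: 4 5-bromo-2-methoxy-4-(prop-2-en-1-yl)phenol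
Conditions: K2CO3 (0.2 equiv), MeOH, 25 °C
Reagents that add atoms: none
Why: Base-catalysed transesterification (methanolysis) of the aryl acetate frees the phenol that will become the ring oxygen.

Step 3
Reactants: 4 5-bromo-2-methoxy-4-(prop-2-en-1-yl)phenol; 5 N-iodosuccinimide
Product: 6 3-bromo-2-iodo-6-methoxy-4-(prop-2-en-1-yl)phenol
Conditions: NIS (1.05 equiv), TsOH·H2O (10 mol%), MeCN, 0 → 25 °C
Reagents that add atoms: N-iodosuccinimide (5), O=C1CCC(=O)N1I
Why: Electrophilic aromatic iodination of the free phenol at its only open ortho/para position, between OH and Br.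

Step 4
Reactants: 6 3-bromo-2-iodo-6-methoxy-4-(prop-2-en-1-yl)phenol; 7 ethynyltrimethylsilane
Product: 10 4-bromo-7-methoxy-5-(prop-2-en-1-yl)-1-benzofuran, via silylalkynyl phenol 8 (not isolated), via ethynyl phenol 9 (not isolated)
Conditions: Pd(PPh3)2Cl2 (3 mol%), CuI (5 mol%), Et3N/THF, 25 °C; then TBAF (2 equiv), 65 °C
Reagents that add atoms: ethynyltrimethylsilane (7), C#C[Si](C)(C)C
Why: Sonogashira coupling should occur at C–I in preference to C–Br, after which fluoride removes the silyl group and promotes 5-endo-dig cycloisomerisation of the o-ethynylphenoxide to the benzofuran.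

Step 5
Reactants: 10 4-bromo-7-methoxy-5-(prop-2-en-1-yl)-1-benzofuran
Product: 11 4-bromo-5-(prop-2-en-1-yl)-1-benzofuran-7-ol
Conditions: BBr3 (1.2 equiv), CH2Cl2, −78 → 0 °C; then H2O
Reagents that add atoms: none
Why: Lewis-acid ether cleavage (SN2 attack of bromide on the boron-activated O–CH3) removes the methyl group at low temperature, where the aromatic furan, the aryl bromide and the allyl group should survive, so that the acid-labile MOM group can take its place.

Step 6
Reactants: 11 4-bromo-5-(prop-2-en-1-yl)-1-benzofuran-7-ol; 12 chloromethyl methyl ether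
Product: 13 4-bromo-7-(methoxymethoxy)-5-(prop-2-en-1-yl)-1-benzofuran
Conditions: MOMCl (1.5 equiv), i-Pr2NEt (2 equiv), CH2Cl2, 0 → 25 °C
Reagents that add atoms: chloromethyl methyl ether (12), COCCl
Why: O-Alkylation of the phenol (Williamson-type acetal formation) installs a group that tolerates organometallic and reducing conditions and leaves under mild acid.

Step 7
Reactants: 13 4-bromo-7-(methoxymethoxy)-5-(prop-2-en-1-yl)-1-benzofuran; 14 tributyl(3-methylbut-2-en-1-yl)stannane
Product: 15 7-(methoxymethoxy)-4-(3-methylbut-2-en-1-yl)-5-(prop-2-en-1-yl)-1-benzofuran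
Conditions: Pd2(dba)3 (2.5 mol%), P(t-Bu)3·HBF4 (10 mol%), CsF (2.2 equiv), dioxane, 90 °C
Reagents that add atoms: tributyl(3-methylbut-2-en-1-yl)stannane (14), CCCC[Sn](CCCC)(CCCC)CC=C(C)C
Why: Stille cross-coupling with a bulky electron-rich phosphine suited to the hindered aryl bromide; the prenyl group is expected to be delivered at its unsubstituted (α) terminus.

Step 8
Reactants: 16 4-bromobenzene-1,3-diol; 17 1-bromo-3-methylbut-2-ene
Product: 18 2-bromo-5-[(3-methylbut-2-en-1-yl)oxy]phenol
Conditions: prenyl bromide (1.0 equiv), K2CO3 (1.1 equiv), acetone, 25 °C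
Reagents that add atoms: 1-bromo-3-methylbut-2-ene (17), CC(C)=CCBr
Why: Williamson etherification, expected to favour the less hindered and more nucleophilic oxygen para to bromine, with one equivalent of halide limiting bis-alkylation.

Step 9
Reactants: 18 2-bromo-5-[(3-methylbut-2-en-1-yl)oxy]phenol
Product: 19 4-bromo-6-(2-methylbut-3-en-2-yl)benzene-1,3-diol
Conditions: N,N-diethylaniline, 190 °C
Reagents that add atoms: none
Why: Aromatic Claisen ([3,3]-sigmatropic) rearrangement with allyl inversion gives the 1,1-dimethylallyl group at the less hindered ortho carbon (para to the other oxygen); bromine blocks the para position and so the subsequent Cope shift.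

Step 10
Reactants: 19 4-bromo-6-(2-methylbut-3-en-2-yl)benzene-1,3-diol; 12 chloromethyl methyl ether
Product: 20 1-bromo-2,4-bis(methoxymethoxy)-5-(2-methylbut-3-en-2-yl)benzene
Conditions: NaH (2.4 equiv), MOMCl (2.4 equiv), DMF, 0 → 25 °C
Reagents that add atoms: chloromethyl methyl ether (12), COCCl
Why: Double O-alkylation of the sodium phenoxides; the strong base is chosen because one hydroxyl is flanked by the quaternary carbon.

Step 11
Reactants: 15 7-(methoxymethoxy)-4-(3-methylbut-2-en-1-yl)-5-(prop-2-en-1-yl)-1-benzofuran; 20 1-bromo-2,4-bis(methoxymethoxy)-5-(2-methylbut-3-en-2-yl)benzene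
Product: 22 5-{3-[2,4-bis(methoxymethoxy)-5-(2-methylbut-3-en-2-yl)phenyl]propyl}-7-(methoxymethoxy)-4-(3-methylbut-2-en-1-yl)-1-benzofuran, via B-alkyl-9-BBN borane 21 (not isolated)
Conditions: 9-BBN dimer (0.55 equiv), THF, 0 → 25 °C; then 20, Pd(OAc)2 (5 mol%), SPhos (10 mol%), K3PO4 (3 M aq.), 60 °C
Reagents that add atoms: none
Why: 9-BBN should add anti-Markovnikov to the monosubstituted allyl alkene far faster than to the trisubstituted prenyl alkene or the aromatic furan, and the B-alkyl borane then undergoes Suzuki–Miyaura coupling with the aryl bromide, whose own vinyl group meets no free B–H because the borane is consumed first.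

Step 12
Reactants: 22 5-{3-[2,4-bis(methoxymethoxy)-5-(2-methylbut-3-en-2-yl)phenyl]propyl}-7-(methoxymethoxy)-4-(3-methylbut-2-en-1-yl)-1-benzofuran; 23 acetone
Product: 26 6-{3-[2,4-bis(methoxymethoxy)-5-(2-methylbut-3-en-2-yl)phenyl]propyl}-8-(methoxymethoxy)-2,2-dimethyl-5-(3-methylbut-2-en-1-yl)-2H-chromene, via dilithiated ring-opened phenolate 24 (not isolated), via cis-diol 25 (not isolated)
Conditions: Li powder (excess), DTBB (10 mol%), THF, 0 °C; acetone, −78 → 0 °C; H2O; then PPTS (20 mol%), CH2Cl2, 25 °C
Reagents that add atoms: acetone (23), CC(C)=O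
Why: Lithium passes two electrons through the DTBB radical anion into the benzofuran, the only conjugated C=C of 22; the radical anion expels the phenoxide by scission of the O1–C2 (vinyl–O) bond and the second electron gives the chelated (Z)-vinyllithium 24, which adds to acetone so that the carbonyl carbon becomes the new ring atom between oxygen and the former C2. On mild acid the tertiary allylic alcohol of 25 ionises (equivalently, loses water to the o-quinone methide) and the phenol oxygen closes the six-membered ring at the CMe2 terminus, a 6-endo-trig capture of the allyl cation or oxa-6π-electrocyclisation, so the furan becomes the 2,2-dimethyl-2H-pyran by insertion of one carbon. The closest known reaction type is the arene-catalysed reductive ring-opening lithiation of benzofuran with carbonyl trapping, followed by acid cyclodehydration of the cis-diols to 2H-chromenes. No stereocentre is formed; the cis C3=C4 geometry is fixed by the furan ring and should be held in the vinyllithium by O–Li···C chelation at low temperature. The step needs electron transfer to the benzofuran in preference to three aryl MOM ethers and three isolated alkenes, which the lower-lying π* of the styrenyl enol ether and short contact at 0 °C should secure, and cleavage of O–C2 rather than O–C7a, which is favoured because the phenoxide is the better leaving group.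

Step 13
Reactants: 26 6-{3-[2,4-bis(methoxymethoxy)-5-(2-methylbut-3-en-2-yl)phenyl]propyl}-8-(methoxymethoxy)-2,2-dimethyl-5-(3-methylbut-2-en-1-yl)-2H-chromene
Product: 27 Kazinol K, 4-{3-[8-hydroxy-2,2-dimethyl-5-(3-methylbut-2-en-1-yl)-2H-chromen-6-yl]propyl}-6-(2-methylbut-3-en-2-yl)benzene-1,3-diol
Conditions: HCl (2 M in MeOH), 25–40 °C
Reagents that add atoms: none
Why: Acid-catalysed transacetalisation to methanol removes all three MOM groups under conditions that prenyl, 1,1-dimethylallyl and 2,2-dimethylchromene units normally tolerate.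

**Compound list**
1 | 2-methoxy-4-(prop-2-en-1-yl)phenyl acetate (eugenyl acetate) | CC(=O)Oc1ccc(CC=C)cc1OC | starting material
2 | N-bromosuccinimide | O=C1CCC(=O)N1Br | starting material
3 | 5-bromo-2-methoxy-4-(prop-2-en-1-yl)phenyl acetate | CC(=O)Oc1cc(Br)c(CC=C)cc1OC | intermediate
4 | 5-bromo-2-methoxy-4-(prop-2-en-1-yl)phenol | Oc1cc(Br)c(CC=C)cc1OC | intermediate
5 | N-iodosuccinimide | O=C1CCC(=O)N1I | starting material
6 | 3-bromo-2-iodo-6-methoxy-4-(prop-2-en-1-yl)phenol | Oc1c(I)c(Br)c(CC=C)cc1OC | intermediate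
7 | ethynyltrimethylsilane | C#C[Si](C)(C)C | starting material
8 | 3-bromo-6-methoxy-4-(prop-2-en-1-yl)-2-[(trimethylsilyl)ethynyl]phenol | Oc1c(C#C[Si](C)(C)C)c(Br)c(CC=C)cc1OC | intermediate
9 | 3-bromo-2-ethynyl-6-methoxy-4-(prop-2-en-1-yl)phenol | Oc1c(C#C)c(Br)c(CC=C)cc1OC | intermediate
10 | 4-bromo-7-methoxy-5-(prop-2-en-1-yl)-1-benzofuran | COc1cc(CC=C)c(Br)c2ccoc12 | intermediate
11 | 4-bromo-5-(prop-2-en-1-yl)-1-benzofuran-7-ol | Oc1cc(CC=C)c(Br)c2ccoc12 | intermediate
12 | chloromethyl methyl ether | COCCl | starting material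
13 | 4-bromo-7-(methoxymethoxy)-5-(prop-2-en-1-yl)-1-benzofuran | COCOc1cc(CC=C)c(Br)c2ccoc12 | intermediate
14 | tributyl(3-methylbut-2-en-1-yl)stannane | CCCC[Sn](CCCC)(CCCC)CC=C(C)C | starting material
15 | 7-(methoxymethoxy)-4-(3-methylbut-2-en-1-yl)-5-(prop-2-en-1-yl)-1-benzofuran | COCOc1cc(CC=C)c(CC=C(C)C)c2ccoc12 | intermediate
16 | 4-bromobenzene-1,3-diol | Oc1ccc(Br)c(O)c1 | starting material
17 | 1-bromo-3-methylbut-2-ene | CC(C)=CCBr | starting material
18 | 2-bromo-5-[(3-methylbut-2-en-1-yl)oxy]phenol | Oc1cc(OCC=C(C)C)ccc1Br | intermediate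
19 | 4-bromo-6-(2-methylbut-3-en-2-yl)benzene-1,3-diol | Oc1cc(O)c(C(C)(C)C=C)cc1Br | intermediate
20 | 1-bromo-2,4-bis(methoxymethoxy)-5-(2-methylbut-3-en-2-yl)benzene | COCOc1cc(OCOC)c(C(C)(C)C=C)cc1Br | intermediate
21 | 9-{3-[7-(methoxymethoxy)-4-(3-methylbut-2-en-1-yl)-1-benzofuran-5-yl]propyl}-9-borabicyclo[3.3.1]nonane | COCOc1cc(CCCB3C4CCCC3CCC4)c(CC=C(C)C)c2ccoc12 | intermediate
22 | 5-{3-[2,4-bis(methoxymethoxy)-5-(2-methylbut-3-en-2-yl)phenyl]propyl}-7-(methoxymethoxy)-4-(3-methylbut-2-en-1-yl)-1-benzofuran | COCOc1cc(CCCc3cc(C(C)(C)C=C)c(OCOC)cc3OCOC)c(CC=C(C)C)c2ccoc12 | intermediate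
23 | acetone | CC(C)=O | starting material
24 | lithium 4-{3-[2,4-bis(methoxymethoxy)-5-(2-methylbut-3-en-2-yl)phenyl]propyl}-2-[(Z)-2-lithioethenyl]-6-(methoxymethoxy)-3-(3-methylbut-2-en-1-yl)phenolate | [Li]Oc1c(OCOC)cc(CCCc2cc(C(C)(C)C=C)c(OCOC)cc2OCOC)c(CC=C(C)C)c1/C=C\[Li] | intermediate
25 | 4-{3-[2,4-bis(methoxymethoxy)-5-(2-methylbut-3-en-2-yl)phenyl]propyl}-2-[(1Z)-3-hydroxy-3-methylbut-1-en-1-yl]-6-(methoxymethoxy)-3-(3-methylbut-2-en-1-yl)phenol (first formed as its dilithium salt) | Oc1c(OCOC)cc(CCCc2cc(C(C)(C)C=C)c(OCOC)cc2OCOC)c(CC=C(C)C)c1/C=C\C(C)(C)O | intermediate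
26 | 6-{3-[2,4-bis(methoxymethoxy)-5-(2-methylbut-3-en-2-yl)phenyl]propyl}-8-(methoxymethoxy)-2,2-dimethyl-5-(3-methylbut-2-en-1-yl)-2H-chromene | COCOc1cc(CCCc3cc(C(C)(C)C=C)c(OCOC)cc3OCOC)c(CC=C(C)C)c2C=CC(C)(C)Oc12 | intermediate
27 | Kazinol K, 4-{3-[8-hydroxy-2,2-dimethyl-5-(3-methylbut-2-en-1-yl)-2H-chromen-6-yl]propyl}-6-(2-methylbut-3-en-2-yl)benzene-1,3-diol | C=CC(C)(C)c1cc(CCCc2cc(O)c3c(c2CC=C(C)C)C=CC(C)(C)O3)c(O)cc1O | target

**Step count and risks**
Total steps: 13. Longest linear sequence: 10 (steps 1–7, 11, 12, 13).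

The three steps most likely to fail:

Step 12. Electron transfer to the electron-rich, trisubstituted benzofuran may be slow, so that reductive C–O cleavage of the aryl MOM ethers competes. The vinyllithium may be protonated before acetone arrives, by the prenyl CH2 or by the arene C–H between the two OMOM groups, and the cis geometry may partly erode. The fallback gives up the benzofuran and builds the chromene by the aryl propargyl ether Claisen route; it sets out from phenol 4 and comes back at target 27. Phenol 4 is O-alkylated with 3-chloro-3-methylbut-1-yne (CuCl2 cat., DBU, MeCN, 0 °C) to 1-bromo-4-methoxy-5-[(2-methylbut-3-yn-2-yl)oxy]-2-(prop-2-en-1-yl)benzene F1. Heating in xylene at 140 °C (Claisen rearrangement, [1,5]-H shift and oxa-6π closure at the only free ortho position) should give 5-bromo-8-methoxy-2,2-dimethyl-6-(prop-2-en-1-yl)-2H-chromene F2. Stille prenylation under the conditions of step 7 should give 8-methoxy-2,2-dimethyl-5-(3-methylbut-2-en-1-yl)-6-(prop-2-en-1-yl)-2H-chromene F3. Hydroboration of its allyl group with 9-BBN gives the B-alkyl borane F4, which is coupled with 20 as in step 11 to the methyl ether analogue of 26, F5. Lithium diphenylphosphide (THF, 25–50 °C) should cleave the one aryl methyl ether to 6-{3-[2,4-bis(methoxymethoxy)-5-(2-methylbut-3-en-2-yl)phenyl]propyl}-2,2-dimethyl-5-(3-methylbut-2-en-1-yl)-2H-chromen-8-ol F6, and removal of the two MOM groups under the conditions of step 13 reaches 27.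

Step 9. Migration may go in part to the carbon between the two oxygens; at 190 °C the o-(1,1-dimethylallyl)phenol may also rearrange further (abnormal Claisen), cyclise onto its own hydroxyl or lose the prenyl group. Incomplete oxygen selectivity in step 8 would add to this. The fallback replaces the rearrangement by cross-coupling; it sets out from 16 and comes back at 20. Iodination of 16 (NIS, MeCN, 0 °C) at the open position ortho/para to the hydroxyls gives 4-bromo-6-iodobenzene-1,3-diol F7. Double MOM protection as in step 10 gives 1-bromo-5-iodo-2,4-bis(methoxymethoxy)benzene F8. A ligand-controlled γ-selective Suzuki–Miyaura coupling of the C–I bond with 4,4,5,5-tetramethyl-2-(3-methylbut-2-en-1-yl)-1,3,2-dioxaborolane (Pd with a biaryl dialkylphosphine chosen for branched selectivity, K3PO4, aq. MeCN, 40 °C) should then give 20 directly.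

Step 7. Oxidative addition at the hindered, electron-rich C–Br bond may be slow; the prenyl group may be transferred through its γ-carbon to give the 1,1-dimethylallyl isomer; and the neighbouring allyl double bond may migrate into conjugation. The fallback reverses the polarity of the partners; it sets out from 13 and comes back at 15. Miyaura borylation of 13 (B2pin2, Pd(dppf)Cl2, KOAc, dioxane, 90 °C) gives 2-[7-(methoxymethoxy)-5-(prop-2-en-1-yl)-1-benzofuran-4-yl]-4,4,5,5-tetramethyl-1,3,2-dioxaborolane F9. Palladium-catalysed allyl–aryl coupling of F9 with 17 (Pd(PPh3)4, K2CO3, THF/H2O, 60 °C) through a π-prenyl palladium intermediate should join the aryl group to the unsubstituted terminus and give 15.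

**Further compounds**
F1 | step 12 | 1-bromo-4-methoxy-5-[(2-methylbut-3-yn-2-yl)oxy]-2-(prop-2-en-1-yl)benzene | C#CC(C)(C)Oc1cc(Br)c(CC=C)cc1OC
F2 | step 12 | 5-bromo-8-methoxy-2,2-dimethyl-6-(prop-2-en-1-yl)-2H-chromene | COc1cc(CC=C)c(Br)c2C=CC(C)(C)Oc12
F3 | step 12 | 8-methoxy-2,2-dimethyl-5-(3-methylbut-2-en-1-yl)-6-(prop-2-en-1-yl)-2H-chromene | COc1cc(CC=C)c(CC=C(C)C)c2C=CC(C)(C)Oc12
F4 | step 12 | 9-{3-[8-methoxy-2,2-dimethyl-5-(3-methylbut-2-en-1-yl)-2H-chromen-6-yl]propyl}-9-borabicyclo[3.3.1]nonane | COc1cc(CCCB3C4CCCC3CCC4)c(CC=C(C)C)c2C=CC(C)(C)Oc12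
F5 | step 12 | 6-{3-[2,4-bis(methoxymethoxy)-5-(2-methylbut-3-en-2-yl)phenyl]propyl}-8-methoxy-2,2-dimethyl-5-(3-methylbut-2-en-1-yl)-2H-chromene | COc1cc(CCCc3cc(C(C)(C)C=C)c(OCOC)cc3OCOC)c(CC=C(C)C)c2C=CC(C)(C)Oc12
F6 | step 12 | 6-{3-[2,4-bis(methoxymethoxy)-5-(2-methylbut-3-en-2-yl)phenyl]propyl}-2,2-dimethyl-5-(3-methylbut-2-en-1-yl)-2H-chromen-8-ol | Oc1cc(CCCc3cc(C(C)(C)C=C)c(OCOC)cc3OCOC)c(CC=C(C)C)c2C=CC(C)(C)Oc12
F7 | step 9 | 4-bromo-6-iodobenzene-1,3-diol | Oc1cc(O)c(I)cc1Br
F8 | step 9 | 1-bromo-5-iodo-2,4-bis(methoxymethoxy)benzene | COCOc1cc(OCOC)c(I)cc1Br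
F9 | step 7 | 2-[7-(methoxymethoxy)-5-(prop-2-en-1-yl)-1-benzofuran-4-yl]-4,4,5,5-tetramethyl-1,3,2-dioxaborolane | COCOc1cc(CC=C)c(B3OC(C)(C)C(C)(C)O3)c2ccoc12
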